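The earlier runs and the new flask were generated by integration with constants of no real substance, noise included.

One question came up. The meeting had to say how D stands against X in each flask at the end of the run.

| flask | G | E | temperature | remark | time |
|---|---|---|---|---|---|
| north-west | 14 mM | 32.4 mM | 35 °C | run made earlier |  |
| south-west | 21 mM | 32.4 mM | 57 °C | run made earlier |  |
| north-east | 18 mM | 42 mM | 35 °C | run made earlier |  |
| elm | 18 mM | 100 mM | 25 °C |  | 4.0 h |
| larch | 10 mM | 10.0 mM | 25 °C |  | 4.0 h |
| cedar | 12 mM | 15.0 mM | 65 °C |  | 4.0 h |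
| oak | 18 mM | 32.4 mM | 25 °C |  | 4.0 h |

north-west run (percent of the G charged)

| time / h | D / % | X / % |
|---|---|---|
| 0.200 | 12 | 0 |
| 0.333 | 17 | 4 |
| 0.417 | 14 | 3 |
| 0.667 | 16 | 4 |
| 1.00 | 16 | 7 |
| 1.50 | 15 | 7 |
| 2.50 | 15 | 12 |

south-west run (percent of the G charged)

| time / min | D / % | X / % |
|---|---|---|
| 4.00 | 3 | 6 |
| 6.00 | 4 | 8 |
| 8.00 | 4 | 11 |
| 12.0 | 5 | 16 |
| 20.0 | 2 | 25 |
| 30.0 | 2 | 36 |
| 50.0 | 0 | 49 |

north-east run (percent of the G charged)

| time / h | D / % | X / % |
|---|---|---|
| 0.500 | 21 | 3 |
| 1.00 | 19 | 5 |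
| 1.50 | 20 | 7 |
| 2.00 | 17 | 10 |
| 2.50 | 17 | 13 |

(scatter of a reading: 1.5 percentage points)

- the numbers in the tables scatter with a standard deviation of 1.5 percentage points

1. ranking by share of D in all that became D or X, from high to low, at 4.0 h (elm / larch / cedar / oak)
2. the share of D in all that became D or X of the flask you put first, at 4.0 h
3. the share of D in all that became D or X of the flask you put last, at 4.0 h

The analyst reported that D stops rising early in the north-west run, near 15%, while X keeps climbing to 12%.

I proposed to carry one time, τ = t·D/X: the time at which X catches up with D if G stands still. The share of D, its selectivity, is then τ/(τ+t). Suppose D = K·[E]·[G] at balance, and X grows as k·Ḡ·t, where K and k are the constants of the two steps and Ḡ is the mean of G over the run. Replacing Ḡ by the end value of G gives τ = K[E]/k, which holds no G and grows with E. I named that replacement the weak step.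

The last north-east reading gives τ = 3.27 h at 42 mM of E and 35 °C. The south-west reading at 12.0 min gives 0.0625 h at 32.4 mM of E and 57 °C. Per unit of E, the factor between these two temperatures is 40.4. Taking the logarithm of τ as straight in temperature and τ as proportional to E, I carried this to each flask. So elm has τ = 41.8 h, its catch-up time, and a share of 91.3%. Oak has 13.5 h and larch 4.18 h, and cedar at 65 °C falls to 0.00754 h.

The forecaster read the plateau as “a reversible, exothermic pre-equilibrium” and gave elm > oak > larch > cedar. The forecast put the top at 94% (85% to 97%) and the low at 0.1% (0% to 1%). My order was the same, and my top was lower.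

The simulation gives elm > oak > larch > cedar, with 95.5% for elm and 0% for cedar.

    G + E ⇌ D (K = 20.0 L mol⁻¹, k = 21.0 L mol⁻¹ h⁻¹, Ea = 47.0 kJ mol⁻¹, ΔH = −76.0 kJ mol⁻¹)
    G → X (k = 0.0180 h⁻¹, Ea = 103 kJ mol⁻¹)
    2 G → Q (k = 0.860 L mol⁻¹ h⁻¹, Ea = 68.0 kJ mol⁻¹)
    (constants at 25 °C)

In elm the step G + E ⇌ D relaxes with a half-life of 0.227 h, short against the run of 4.0 h, while G going to X alone has a half-life of 39 h. Elm's end state gives τ = 85.3 h, more than my 41.8 h, and its mean G, 39.8%, stands above the end value of 34.0%. Scaling my τ by free E to the neighbour of elm charged with 40 mM gives 15.7 h, so a share of 79.7%; that flask gives 89.2%.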